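## Retrosynthetic overview

1. The ten-membered carbocycle is closed last, at C4–C5, by an intramolecular Nozaki–Hiyama–Kishi coupling of a C4 enol triflate with the C5 aldehyde; this gives the 4(15)-en-5-ol directly.
2. Before that, the α-methylene γ-lactone is built on the open chain (C7 allyl → C12 aldehyde → α-methylenation → acid → lactonisation on O6) and the C8 angelate is attached by mixed-anhydride acylation.
3. Both oxiranes are installed earlier by two Sharpless epoxidations: an E-allylic alcohol (alkyne carboalumination), then a Z-allylic alcohol (Still–Gennari olefination, iBu2AlH).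
4. The all-syn C6/C7/C8 triad comes first: ketoreductase dynamic kinetic resolution of an α-allyl β-keto ester (C7, C8), then 1,3-syn reduction (C6); O6 and O8 are told apart through a temporary methyl pyranoside.
5. Ring order: temporary oxane (opened again) → oxirane C1/C10 → oxirane C2/C3 → γ-lactone → ten-membered ring.

Assumption: locants C1–C15 are those of the target (lactone oxygen on C6, angelate on C8, methyl C14 on C10, methylene C15 on C4, C11–C13 in the lactone) and are used for all intermediates; compound 1 is taken as a catalogue building block.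

## Route

Step 1
Reactants: 1 methyl 5,5-dimethoxy-3-oxopentanoate; 2 3-bromoprop-1-ene (allyl bromide)
Product: 3 methyl 5,5-dimethoxy-3-oxo-2-(prop-2-en-1-yl)pentanoate (racemic)
Conditions: K2CO3 (1.5 equiv), acetone, reflux
Reagents that add atoms: none
Why: C-alkylation of the β-keto ester enolate at the doubly activated carbon; the new centre is racemic and stays configurationally labile, which step 2 exploits.

Step 2
Reactants: 3 methyl 5,5-dimethoxy-3-oxo-2-(prop-2-en-1-yl)pentanoate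
Product: 4 methyl (2R,3S)-3-hydroxy-5,5-dimethoxy-2-(prop-2-en-1-yl)pentanoate
Conditions: ketoreductase (NADPH-dependent, syn-(2R,3S)-selective, picked from a commercial panel), NADP+ (cat.), iPrOH (10 vol%), KH2PO4/K2HPO4 buffer pH 7.5, MgSO4 (2 mM), 30 °C
Reagents that add atoms: none
Why: enzymatic ketone reduction under dynamic kinetic resolution: the α-centre of 3 racemises in the buffer while the ketoreductase reduces only one enantiomer from one carbonyl face, so C7 and C8 (syn) are set in one asymmetric catalytic step that leaves the alkene and acetal untouched.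

Step 3
Reactants: 4 methyl (2R,3S)-3-hydroxy-5,5-dimethoxy-2-(prop-2-en-1-yl)pentanoate
Product: 5 (2R,3S)-3-hydroxy-N,5,5-trimethoxy-N-methyl-2-(prop-2-en-1-yl)pentanamide
Conditions: MeNH(OMe)·HCl (3 equiv), iPrMgCl (6 equiv), THF, −20 °C
Reagents that add atoms: N,O-dimethylhydroxylamine hydrochloride, CNOC.Cl
Why: direct ester aminolysis by the magnesium amide (Weinreb amide formation); the cold, non-enolising conditions leave C7 and C8 untouched.

Step 4
Reactants: 6 (4-methoxyphenyl)methanol; 7 tributyl(iodomethyl)stannane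
Product: 8 tributyl{[(4-methoxyphenyl)methoxy]methyl}stannane
Conditions: NaH, THF–DMF, 0 °C to rt
Reagents that add atoms: none
Why: Williamson etherification of the alkoxide with the primary iodide gives the precursor of the hydroxymethyl anion equivalent.

Step 5
Reactants: 5 (2R,3S)-3-hydroxy-N,5,5-trimethoxy-N-methyl-2-(prop-2-en-1-yl)pentanamide; 8 tributyl{[(4-methoxyphenyl)methoxy]methyl}stannane
Product: 10 (3R,4S)-4-hydroxy-6,6-dimethoxy-1-[(4-methoxyphenyl)methoxy]-3-(prop-2-en-1-yl)hexan-2-one, via alkoxymethyllithium 9 (not isolated)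
Conditions: 8 (2.6 equiv), nBuLi (2.5 equiv), THF, −78 °C; then 5, −78 °C; aq. NH4Cl
Reagents that add atoms: none
Why: tin–lithium exchange gives the α-alkoxy organolithium, whose addition to the Weinreb amide stops at the chelated tetrahedral adduct and so gives the ketone (C5 introduced) without over-addition.

Step 6
Reactants: 10 (3R,4S)-4-hydroxy-6,6-dimethoxy-1-[(4-methoxyphenyl)methoxy]-3-(prop-2-en-1-yl)hexan-2-one
Product: 11 (2S,3R,4S)-6,6-dimethoxy-1-[(4-methoxyphenyl)methoxy]-3-(prop-2-en-1-yl)hexane-2,4-diol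
Conditions: Et2BOMe (1.1 equiv), NaBH4, THF–MeOH 4:1, −78 °C; AcOH quench, MeOH co-evaporation
Reagents that add atoms: none
Why: Narasaka–Prasad reduction: hydride attacks the six-membered boron chelate of the β-hydroxy ketone axially, giving the 1,3-syn diol and thereby C6 (all-syn C6/C7/C8).

Step 7
Reactants: 11 (2S,3R,4S)-6,6-dimethoxy-1-[(4-methoxyphenyl)methoxy]-3-(prop-2-en-1-yl)hexane-2,4-diol
Product: 12 (4S,5R,6S)-2-methoxy-6-{[(4-methoxyphenyl)methoxy]methyl}-5-(prop-2-en-1-yl)oxan-4-ol (methyl pyranoside, both anomers)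
Conditions: PPTS (5 mol%), 4 Å molecular sieves, CH2Cl2, rt
Reagents that add atoms: none
Why: acid-catalysed transacetalisation: only O6 can reach C10 through a six-membered ring (O8 would need an oxetane), so the cyclic acetal ties up O6 and leaves O8 free; the anomeric centre is temporary.

Step 8
Reactants: 12 methyl pyranoside
Product: 13 4-O-(tert-butyldimethylsilyl) ether of 12 (C8–OTBS, both anomers)
Conditions: TBSOTf, 2,6-lutidine, CH2Cl2, −78 to 0 °C
Reagents that add atoms: tert-butyldimethylsilyl trifluoromethanesulfonate, CC(C)(C)[Si](C)(C)OS(=O)(=O)C(F)(F)F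
Why: silylation of the only free hydroxyl (hindered secondary, hence the triflate) fixes the O8 protecting group.

Step 9
Reactants: 13 C8–OTBS methyl pyranoside
Product: 14 4-[(tert-butyldimethylsilyl)oxy]-6-{[(4-methoxyphenyl)methoxy]methyl}-5-(prop-2-en-1-yl)oxan-2-ol (lactol, both anomers)
Conditions: AcOH–H2O–THF 3:1:1, 45 °C
Reagents that add atoms: water, O
Why: hydrolysis of a 2-deoxy glycoside, which is far more acid-labile than the secondary TBS ether or the PMB ether.

Step 10
Reactants: 14 lactol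
Product: 15 (2S,3S,4S)-4-[(tert-butyldimethylsilyl)oxy]-1-[(4-methoxyphenyl)methoxy]-3-(prop-2-en-1-yl)hept-6-yn-2-ol
Conditions: dimethyl (1-diazo-2-oxopropyl)phosphonate, K2CO3, MeOH, 0 °C to rt
Reagents that add atoms: dimethyl (1-diazo-2-oxopropyl)phosphonate, COP(=O)(OC)C(=[N+]=[N-])C(C)=O
Why: Seyferth–Gilbert homologation (Ohira–Bestmann variant) of the open-chain aldehyde tautomer gives the terminal alkyne (C1 added) and releases O6 as the only free hydroxyl.

Step 11
Reactants: 15 alkynol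
Product: 16 C6-O-triethylsilyl ether of 15
Conditions: TESCl, imidazole, DMF, 0 °C to rt
Reagents that add atoms: chlorotriethylsilane, CC[Si](Cl)(CC)CC
Why: silylation gives O6 a group that can later be removed in the presence of the O8 TBS ether.

Step 12
Reactants: 16 alkyne
Product: 18 (2E)-5-[(tert-butyldimethylsilyl)oxy]-8-[(4-methoxyphenyl)methoxy]-3-methyl-6-(prop-2-en-1-yl)-7-[(triethylsilyl)oxy]oct-2-en-1-ol, via alkenyldimethylalane 17 (not isolated)
Conditions: AlMe3 (3 equiv), Cp2ZrCl2 (0.25 equiv), CH2Cl2, 0 °C to rt; evaporate, THF, nBuLi (1.1 equiv), −78 °C; (CH2O)n, −78 °C to rt; aq. potassium sodium tartrate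
Reagents that add atoms: trimethylaluminium, C[Al](C)C; formaldehyde (as paraformaldehyde), C=O
Why: Negishi zirconium-catalysed carboalumination adds Me and Al syn across the alkyne (methyl C14 on C10, Al on C1), and the alanate traps formaldehyde with retention, so the trisubstituted alkene is E.

Step 13
Reactants: 18 E-allylic alcohol
Product: 19 (1R,10R)-1,10-epoxide of 18 (2,3-epoxy alcohol, C2 = CH2OH)
Conditions: Ti(OiPr)4 (10 mol%), D-(−)-diethyl tartrate (12 mol%), tBuOOH (2 equiv), 4 Å molecular sieves, CH2Cl2, −20 °C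
Reagents that add atoms: tert-butyl hydroperoxide, CC(C)(C)OO
Why: Sharpless asymmetric epoxidation: the D-tartrate titanium complex delivers oxygen to the face opposite to that used by L-tartrate in the geraniol case, giving the (1R,10R) oxirane under catalyst control while the isolated allyl group is not touched.

Step 14
Reactants: 19 epoxy alcohol
Product: 20 epoxy aldehyde (C2 = CHO, oxirane as in 19)
Conditions: Dess–Martin periodinane, NaHCO3, CH2Cl2, 0 °C to rt
Reagents that add atoms: none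
Why: buffered Dess–Martin oxidation of the primary alcohol stops at the aldehyde and does not open the oxirane.

Step 15
Reactants: 20 epoxy aldehyde
Product: 21 methyl (Z)-enoate (C2=C3 Z, C4 = CO2Me)
Conditions: (CF3CH2O)2P(O)CH2CO2Me, KN(SiMe3)2, 18-crown-6, THF, −78 °C
Reagents that add atoms: methyl 2-[bis(2,2,2-trifluoroethoxy)phosphoryl]acetate, COC(=O)CP(=O)(OCC(F)(F)F)OCC(F)(F)F
Why: Still–Gennari modification of the Horner–Wadsworth–Emmons olefination: fast, irreversible elimination from the kinetic adduct gives the Z-alkene (C3 and C4 added).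

Step 16
Reactants: 21 Z-enoate
Product: 22 Z-allylic alcohol (C4 = CH2OH)
Conditions: iBu2AlH (2.5 equiv), CH2Cl2, −78 °C; aq. potassium sodium tartrate
Reagents that add atoms: none
Why: 1,2-reduction of the enoate at low temperature keeps the Z geometry and the vinyl oxirane.

Step 17
Reactants: 22 Z-allylic alcohol
Product: 23 bis-epoxy alcohol (new cis-oxirane, C2 S and C3 S; C4 = CH2OH)
Conditions: Ti(OiPr)4 (20 mol%), L-(+)-diethyl tartrate (24 mol%), tBuOOH (2 equiv), 4 Å molecular sieves, CH2Cl2, −20 °C, 48 h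
Reagents that add atoms: tert-butyl hydroperoxide, CC(C)(C)OO
Why: Sharpless asymmetric epoxidation of the Z-allylic alcohol: L-tartrate directs oxygen to the face that gives (2S,3S), which is also the face anti to the quaternary C10 in the A(1,3)-minimised conformer (matched case), and the Z geometry gives the cis-oxirane.

Step 18
Reactants: 23 bis-epoxy alcohol
Product: 24 bis-epoxy aldehyde (C4 = CHO)
Conditions: Dess–Martin periodinane, NaHCO3, CH2Cl2, 0 °C to rt
Reagents that add atoms: none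
Why: buffered Dess–Martin oxidation of the primary alcohol is compatible with both oxiranes.

Step 19
Reactants: 24 bis-epoxy aldehyde
Product: 25 secondary alcohol (C4 = CH(OH)CH3, both C4 epimers)
Conditions: MeMgBr (1.3 equiv), THF, −78 °C; aq. NH4Cl
Reagents that add atoms: methylmagnesium bromide, C[Mg]Br
Why: Grignard 1,2-addition to the aldehyde (C15 introduced) is much faster than oxirane opening at −78 °C; the C4 carbinol configuration is removed in step 20.

Step 20
Reactants: 25 secondary alcohol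
Product: 26 methyl ketone (C4 = C(=O)CH3)
Conditions: Dess–Martin periodinane, NaHCO3, CH2Cl2, rt
Reagents that add atoms: none
Why: Dess–Martin oxidation converges both C4 epimers to one α,β-epoxy ketone.

Step 21
Reactants: 26 methyl ketone
Product: 28 enol triflate (C4(OTf)=C15H2), via potassium enolate 27 (not isolated)
Conditions: KN(SiMe3)2 (1.2 equiv), THF, −78 °C; then PhNTf2, −78 to 0 °C
Reagents that add atoms: N-phenylbis(trifluoromethanesulfonimide), O=S(=O)(N(c1ccccc1)S(=O)(=O)C(F)(F)F)C(F)(F)F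
Why: kinetic enolisation occurs only at the methyl group (the oxirane C–H would give a strained oxiranyl enolate), and O-sulfonylation gives the 1,1-disubstituted alkenyl triflate that carries C15 as the future exocyclic methylene.

Step 22
Reactants: 28 enol triflate
Product: 29 aldehyde (C7 side chain CH2–CHO, C12 = CHO)
Conditions: OsO4 (2 mol%), NaIO4 (4 equiv), 2,6-lutidine, dioxane–H2O 3:1, rt
Reagents that add atoms: sodium periodate (oxygen source relayed by OsO4), [Na+].[O-][I](=O)(=O)=O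
Why: Lemieux–Johnson oxidative cleavage is selective for the electron-rich monosubstituted alkene over the electron-poor enol triflate.

Step 23
Reactants: 29 aldehyde
Product: 30 α-methylene aldehyde (C11(=C13H2)–C12HO)
Conditions: 37% aq. HCHO, pyrrolidine (10 mol%), propionic acid (10 mol%), iPrOH, 45 °C
Reagents that add atoms: formaldehyde, C=O
Why: organocatalytic Mannich condensation–elimination (α-methylenation of an aldehyde through its enamine) installs C13 without strong base.

Step 24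
Reactants: 30 α-methylene aldehyde
Product: 31 acrylic acid (C12 = CO2H)
Conditions: NaClO2, NaH2PO4, 2-methylbut-2-ene, tBuOH–H2O, 0 °C to rt
Reagents that add atoms: sodium chlorite, [Na+].[O-][Cl]=O
Why: Pinnick oxidation converts the enal to the acid without touching the alkenes, with the hypochlorite scavenged by 2-methylbut-2-ene.

Step 25
Reactants: 31 acrylic acid
Product: 33 trans α-methylene γ-lactone (O6–C12; C8–OTBS, C5–OPMB), via hydroxy acid 32 (not isolated)
Conditions: HF·pyridine, pyridine, THF, 0 °C to rt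
Reagents that add atoms: none
Why: the TES ether is cleaved selectively over the TBS ether and the freed γ-hydroxy acid lactonises (intramolecular acyl substitution); only O6 is free, so only the 6,12-lactone forms, and its trans fusion follows from the C6/C7 configurations already set.

Step 26
Reactants: 33 lactone
Product: 34 C8 alcohol
Conditions: HF·pyridine (excess), pyridine, THF, rt
Reagents that add atoms: none
Why: buffered fluoride desilylation removes the secondary TBS ether under conditions that the oxiranes, the enol triflate and the α-methylene lactone tolerate.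

Step 27
Reactants: 34 C8 alcohol; 35 angelic acid, (2Z)-2-methylbut-2-enoic acid
Product: 37 C8 angelate, via mixed anhydride 36 (not isolated)
Conditions: 35 (3 equiv), 2,4,6-trichlorobenzoyl chloride, Et3N, toluene, rt, salt filtered off; then 34, toluene, 75 °C (no DMAP)
Reagents that add atoms: none
Why: Yamaguchi-type mixed-anhydride acylation without a nucleophilic catalyst transfers the angeloyl group with its Z geometry intact (no isomerisation to tiglate).

Step 28
Reactants: 37 C8 angelate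
Product: 38 C5 primary alcohol
Conditions: DDQ (1.5 equiv), CH2Cl2–pH 7 buffer 10:1, 0 °C
Reagents that add atoms: none
Why: oxidative cleavage of the p-methoxybenzyl ether through its benzylic oxocarbenium ion is neutral and leaves esters, oxiranes and the enol triflate intact.

Step 29
Reactants: 38 C5 primary alcohol
Product: 39 C5 aldehyde (seco-aldehyde)
Conditions: Dess–Martin periodinane, NaHCO3, CH2Cl2, 0 °C; used at once
Reagents that add atoms: none
Why: buffered Dess–Martin oxidation gives the α-acyloxy aldehyde without epimerising C6.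

Step 30
Reactants: 39 C5 aldehyde
Product: 41 target, (1R,2S,3S,5R,6S,7R,8S,10R)-8-angeloyloxy-1,10:2,3-diepoxy-5-hydroxygermacra-4(15),11(13)-dien-12,6-olide, via alkenylchromium dichloride 40 (not isolated)
Conditions: CrCl2 (8 equiv), NiCl2 (0.1 equiv), degassed DMF–THF 3:1, 2 mM, slow addition, rt; aq. NaHCO3/serine work-up
Reagents that add atoms: none
Why: intramolecular Nozaki–Hiyama–Kishi reaction: zerovalent nickel inserts into the C–OTf bond, transmetalation gives the weakly basic trivalent alkenylchromium, and this adds to the aldehyde anti to the C6–O bond (polar Felkin–Anh) to give the 5,6-anti alcohol (5R) and close the ten-membered ring.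

## Compound list

1 | methyl 5,5-dimethoxy-3-oxopentanoate | COC(=O)CC(=O)CC(OC)OC | starting material
2 | 3-bromoprop-1-ene (allyl bromide) | C=CCBr | starting material
3 | methyl 5,5-dimethoxy-3-oxo-2-(prop-2-en-1-yl)pentanoate, racemic | COC(=O)C(CC=C)C(=O)CC(OC)OC | intermediate
4 | methyl (2R,3S)-3-hydroxy-5,5-dimethoxy-2-(prop-2-en-1-yl)pentanoate | COC(=O)[C@H](CC=C)[C@@H](O)CC(OC)OC | intermediate
5 | (2R,3S)-3-hydroxy-N,5,5-trimethoxy-N-methyl-2-(prop-2-en-1-yl)pentanamide | CON(C)C(=O)[C@H](CC=C)[C@@H](O)CC(OC)OC | intermediate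
6 | (4-methoxyphenyl)methanol | COc1ccc(CO)cc1 | starting material
7 | tributyl(iodomethyl)stannane | CCCC[Sn](CCCC)(CCCC)CI | starting material
8 | tributyl{[(4-methoxyphenyl)methoxy]methyl}stannane | CCCC[Sn](CCCC)(CCCC)COCc1ccc(OC)cc1 | intermediate
9 | {[(4-methoxyphenyl)methoxy]methyl}lithium | [Li]COCc1ccc(OC)cc1 | intermediate (not isolated)
10 | (3R,4S)-4-hydroxy-6,6-dimethoxy-1-[(4-methoxyphenyl)methoxy]-3-(prop-2-en-1-yl)hexan-2-one | COc1ccc(COCC(=O)[C@H](CC=C)[C@@H](O)CC(OC)OC)cc1 | intermediate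
11 | (2S,3R,4S)-6,6-dimethoxy-1-[(4-methoxyphenyl)methoxy]-3-(prop-2-en-1-yl)hexane-2,4-diol (C6/C7/C8 all-syn) | COc1ccc(COC[C@@H](O)[C@H](CC=C)[C@@H](O)CC(OC)OC)cc1 | intermediate
12 | (4S,5R,6S)-2-methoxy-6-{[(4-methoxyphenyl)methoxy]methyl}-5-(prop-2-en-1-yl)oxan-4-ol, both anomers | COc1ccc(COC[C@H]2OC(OC)C[C@H](O)[C@H]2CC=C)cc1 | intermediate
13 | 4-O-(tert-butyldimethylsilyl) ether of 12, both anomers | COc1ccc(COC[C@H]2OC(OC)C[C@H](O[Si](C)(C)C(C)(C)C)[C@H]2CC=C)cc1 | intermediate
14 | 4-[(tert-butyldimethylsilyl)oxy]-6-{[(4-methoxyphenyl)methoxy]methyl}-5-(prop-2-en-1-yl)oxan-2-ol, ring centres as in 12, both anomers | COc1ccc(COC[C@H]2OC(O)C[C@H](O[Si](C)(C)C(C)(C)C)[C@H]2CC=C)cc1 | intermediate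
15 | (2S,3S,4S)-4-[(tert-butyldimethylsilyl)oxy]-1-[(4-methoxyphenyl)methoxy]-3-(prop-2-en-1-yl)hept-6-yn-2-ol (O6 free, C6/C7/C8 all-syn) | COc1ccc(COC[C@@H](O)[C@H](CC=C)[C@@H](O[Si](C)(C)C(C)(C)C)CC#C)cc1 | intermediate
16 | C6-O-triethylsilyl ether of 15 | COc1ccc(COC[C@@H](O[Si](CC)(CC)CC)[C@H](CC=C)[C@@H](O[Si](C)(C)C(C)(C)C)CC#C)cc1 | intermediate
17 | (E)-alkenyldimethylalane from 16 (Al on C1, methyl on C10, C9 trans to Al) | COc1ccc(COC[C@@H](O[Si](CC)(CC)CC)[C@H](CC=C)[C@@H](O[Si](C)(C)C(C)(C)C)C/C(C)=C/[Al](C)C)cc1 | intermediate (not isolated)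
18 | (2E)-5-[(tert-butyldimethylsilyl)oxy]-8-[(4-methoxyphenyl)methoxy]-3-methyl-6-(prop-2-en-1-yl)-7-[(triethylsilyl)oxy]oct-2-en-1-ol | COc1ccc(COC[C@@H](O[Si](CC)(CC)CC)[C@H](CC=C)[C@@H](O[Si](C)(C)C(C)(C)C)C/C(C)=C/CO)cc1 | intermediate
19 | (1R,10R)-1,10-epoxide of 18 (C9 and C2 trans on the oxirane, C2 = CH2OH) | COc1ccc(COC[C@@H](O[Si](CC)(CC)CC)[C@H](CC=C)[C@@H](O[Si](C)(C)C(C)(C)C)C[C@@]2(C)O[C@@H]2CO)cc1 | intermediate
20 | epoxy aldehyde (C2 = CHO, oxirane as in 19) | COc1ccc(COC[C@@H](O[Si](CC)(CC)CC)[C@H](CC=C)[C@@H](O[Si](C)(C)C(C)(C)C)C[C@@]2(C)O[C@@H]2C=O)cc1 | intermediate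
21 | methyl (Z)-enoate (C2=C3 Z, C4 = CO2Me) | COc1ccc(COC[C@@H](O[Si](CC)(CC)CC)[C@H](CC=C)[C@@H](O[Si](C)(C)C(C)(C)C)C[C@@]2(C)O[C@@H]2/C=C\C(=O)OC)cc1 | intermediate
22 | (Z)-allylic alcohol (C4 = CH2OH) | COc1ccc(COC[C@@H](O[Si](CC)(CC)CC)[C@H](CC=C)[C@@H](O[Si](C)(C)C(C)(C)C)C[C@@]2(C)O[C@@H]2/C=C\CO)cc1 | intermediate
23 | bis-epoxy alcohol (cis-oxirane at C2/C3, C2 S and C3 S; C4 = CH2OH) | COc1ccc(COC[C@@H](O[Si](CC)(CC)CC)[C@H](CC=C)[C@@H](O[Si](C)(C)C(C)(C)C)C[C@@]2(C)O[C@@H]2[C@H]2O[C@H]2CO)cc1 | intermediate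
24 | bis-epoxy aldehyde (C4 = CHO) | COc1ccc(COC[C@@H](O[Si](CC)(CC)CC)[C@H](CC=C)[C@@H](O[Si](C)(C)C(C)(C)C)C[C@@]2(C)O[C@@H]2[C@H]2O[C@H]2C=O)cc1 | intermediate
25 | secondary alcohol (C4 = CH(OH)CH3, both C4 epimers) | COc1ccc(COC[C@@H](O[Si](CC)(CC)CC)[C@H](CC=C)[C@@H](O[Si](C)(C)C(C)(C)C)C[C@@]2(C)O[C@@H]2[C@H]2O[C@H]2C(C)O)cc1 | intermediate
26 | methyl ketone (C4 = C(=O)CH3) | COc1ccc(COC[C@@H](O[Si](CC)(CC)CC)[C@H](CC=C)[C@@H](O[Si](C)(C)C(C)(C)C)C[C@@]2(C)O[C@@H]2[C@H]2O[C@H]2C(C)=O)cc1 | intermediate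
27 | potassium enolate of 26 (C4(OK)=C15H2) | COc1ccc(COC[C@@H](O[Si](CC)(CC)CC)[C@H](CC=C)[C@@H](O[Si](C)(C)C(C)(C)C)C[C@@]2(C)O[C@@H]2[C@H]2O[C@H]2C(=C)[O-])cc1.[K+] | intermediate (not isolated)
28 | enol triflate (C4(OTf)=C15H2) | COc1ccc(COC[C@@H](O[Si](CC)(CC)CC)[C@H](CC=C)[C@@H](O[Si](C)(C)C(C)(C)C)C[C@@]2(C)O[C@@H]2[C@H]2O[C@H]2C(=C)OS(=O)(=O)C(F)(F)F)cc1 | intermediate
29 | aldehyde (C7 side chain CH2–CHO) | COc1ccc(COC[C@@H](O[Si](CC)(CC)CC)[C@H](CC=O)[C@@H](O[Si](C)(C)C(C)(C)C)C[C@@]2(C)O[C@@H]2[C@H]2O[C@H]2C(=C)OS(=O)(=O)C(F)(F)F)cc1 | intermediate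
30 | α-methylene aldehyde (C11(=CH2)–CHO) | COc1ccc(COC[C@@H](O[Si](CC)(CC)CC)[C@H](C(=C)C=O)[C@@H](O[Si](C)(C)C(C)(C)C)C[C@@]2(C)O[C@@H]2[C@H]2O[C@H]2C(=C)OS(=O)(=O)C(F)(F)F)cc1 | intermediate
31 | acrylic acid (C12 = CO2H) | COc1ccc(COC[C@@H](O[Si](CC)(CC)CC)[C@H](C(=C)C(=O)O)[C@@H](O[Si](C)(C)C(C)(C)C)C[C@@]2(C)O[C@@H]2[C@H]2O[C@H]2C(=C)OS(=O)(=O)C(F)(F)F)cc1 | intermediate
32 | hydroxy acid (O6 free) | COc1ccc(COC[C@@H](O)[C@H](C(=C)C(=O)O)[C@@H](O[Si](C)(C)C(C)(C)C)C[C@@]2(C)O[C@@H]2[C@H]2O[C@H]2C(=C)OS(=O)(=O)C(F)(F)F)cc1 | intermediate (not isolated)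
33 | trans α-methylene γ-lactone (C8–OTBS, C5–OPMB, enol triflate) | COc1ccc(COC[C@H]2OC(=O)C(=C)[C@@H]2[C@@H](O[Si](C)(C)C(C)(C)C)C[C@@]3(C)O[C@@H]3[C@H]3O[C@H]3C(=C)OS(=O)(=O)C(F)(F)F)cc1 | intermediate
34 | C8 alcohol of 33 | COc1ccc(COC[C@H]2OC(=O)C(=C)[C@@H]2[C@@H](O)C[C@@]3(C)O[C@@H]3[C@H]3O[C@H]3C(=C)OS(=O)(=O)C(F)(F)F)cc1 | intermediate
35 | angelic acid, (2Z)-2-methylbut-2-enoic acid | C/C=C(/C)C(=O)O | starting material
36 | angelic 2,4,6-trichlorobenzoic anhydride | C/C=C(/C)C(=O)OC(=O)c1c(Cl)cc(Cl)cc1Cl | intermediate (not isolated)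
37 | C8 angelate (C5–OPMB, enol triflate) | COc1ccc(COC[C@H]2OC(=O)C(=C)[C@@H]2[C@@H](OC(=O)/C(C)=C\C)C[C@@]3(C)O[C@@H]3[C@H]3O[C@H]3C(=C)OS(=O)(=O)C(F)(F)F)cc1 | intermediate
38 | C5 primary alcohol | OC[C@H]1OC(=O)C(=C)[C@@H]1[C@@H](OC(=O)/C(C)=C\C)C[C@@]1(C)O[C@@H]1[C@H]1O[C@H]1C(=C)OS(=O)(=O)C(F)(F)F | intermediate
39 | C5 aldehyde (seco-aldehyde) | O=C[C@H]1OC(=O)C(=C)[C@@H]1[C@@H](OC(=O)/C(C)=C\C)C[C@@]1(C)O[C@@H]1[C@H]1O[C@H]1C(=C)OS(=O)(=O)C(F)(F)F | intermediate
40 | alkenylchromium dichloride (CrCl2 on C4) | O=C[C@H]1OC(=O)C(=C)[C@@H]1[C@@H](OC(=O)/C(C)=C\C)C[C@@]1(C)O[C@@H]1[C@H]1O[C@H]1C(=C)[Cr](Cl)Cl | intermediate (not isolated)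
41 | CNP0038366.2, (1R,2S,3S,5R,6S,7R,8S,10R)-8-angeloyloxy-1,10:2,3-diepoxy-5-hydroxygermacra-4(15),11(13)-dien-12,6-olide | C=C1C(=O)O[C@H]2[C@H]1[C@@H](OC(=O)/C(C)=C\C)C[C@@]1(C)O[C@@H]1[C@H]1O[C@H]1C(=C)[C@H]2O | target

## Step count and risks

Total step count: 30. Longest linear sequence: 29 steps (steps 1–3 and 5–30 from compound 1); step 4 is the only side branch.

Three steps most likely to fail:

Step 30 (ring closure). The ten-membered ring is strained, the alkenylchromium sits next to the C2/C3 oxirane (β-oxido elimination to an allene is possible), and the macrocyclic transition state may override the Felkin preference at C5. Fallback, setting out from 39 and coming back at 41: if the cyclisation gives mainly the C5 epimer, the centre is reset after ring formation instead of during it. The product of the coupling, 5-epi-CNP0038366.2 F6, is oxidised (Dess–Martin periodinane, NaHCO3, CH2Cl2) to the cross-conjugated C5 ketone F7. The ketone is then reduced under reagent control ((R)-Me-CBS oxazaborolidine, catecholborane, toluene, −78 °C; alkenyl side as the large group), which leaves the α-methylene lactone alone and gives 41.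

Step 17 (second Sharpless epoxidation). Z-allylic alcohols with a branched substituent react slowly, and selectivity rests on the matched-case argument. Fallback, setting out from 20 and coming back at 25: the facial control is moved to a stereodefined secondary carbinol. Olefination of 20 with bis(2,2,2-trifluoroethyl) (2-oxopropyl)phosphonate (KN(SiMe3)2, 18-crown-6, THF, −78 °C) gives the (Z)-enone F4. (S)-Me-CBS reduction (catecholborane, toluene, −78 °C) gives the (4R) Z-allylic alcohol F5. mCPBA (NaHCO3, CH2Cl2, 0 °C) then epoxidises syn to the hydroxyl in the A(1,3)-minimised conformer (threo), giving 25 as a single C4 epimer with the required (2S,3S) oxirane; step 20 follows as written.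

Step 2 (ketoreductase dynamic kinetic resolution). A panel enzyme must accept the bulky acetal side chain and give the syn isomer with high selectivity. Fallback, setting out from 1 and coming back at 4: the enzyme is given the simpler, well-precedented task of reducing the unsubstituted keto ester. A ketoreductase (NADP+, iPrOH, buffer pH 7) converts 1 into methyl (3R)-3-hydroxy-5,5-dimethoxypentanoate F1. Fráter–Seebach allylation (LiN(iPr)2 2.2 equiv, THF, −78 to −20 °C, then 2) gives the anti product methyl (2R,3R)-3-hydroxy-5,5-dimethoxy-2-(prop-2-en-1-yl)pentanoate F2. Mitsunobu inversion at C8 (chloroacetic acid, PPh3, DIAD, toluene, 0 °C) gives methyl (2R,3S)-3-[(chloroacetyl)oxy]-5,5-dimethoxy-2-(prop-2-en-1-yl)pentanoate F3. Thiourea with NaHCO3 in EtOH (rt) removes the chloroacetate without base-induced elimination and gives 4.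

## Further compounds

F1 | step 2 | methyl (3R)-3-hydroxy-5,5-dimethoxypentanoate | COC(=O)C[C@H](O)CC(OC)OC
F2 | step 2 | methyl (2R,3R)-3-hydroxy-5,5-dimethoxy-2-(prop-2-en-1-yl)pentanoate | COC(=O)[C@H](CC=C)[C@H](O)CC(OC)OC
F3 | step 2 | methyl (2R,3S)-3-[(chloroacetyl)oxy]-5,5-dimethoxy-2-(prop-2-en-1-yl)pentanoate | COC(=O)[C@H](CC=C)[C@@H](OC(=O)CCl)CC(OC)OC
F4 | step 17 | (Z)-enone (C2=C3 Z, C4 = C(=O)CH3, oxirane as in 19) | COc1ccc(COC[C@@H](O[Si](CC)(CC)CC)[C@H](CC=C)[C@@H](O[Si](C)(C)C(C)(C)C)C[C@@]2(C)O[C@@H]2/C=C\C(C)=O)cc1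
F5 | step 17 | (4R) Z-allylic alcohol (C4 = CH(OH)CH3) | COc1ccc(COC[C@@H](O[Si](CC)(CC)CC)[C@H](CC=C)[C@@H](O[Si](C)(C)C(C)(C)C)C[C@@]2(C)O[C@@H]2/C=C\[C@@H](C)O)cc1
F6 | step 30 | 5-epi-CNP0038366.2 (5S alcohol) | C=C1C(=O)O[C@H]2[C@H]1[C@@H](OC(=O)/C(C)=C\C)C[C@@]1(C)O[C@@H]1[C@H]1O[C@H]1C(=C)[C@@H]2O
F7 | step 30 | C5 ketone of the macrocycle (4(15)-en-5-one) | C=C1C(=O)O[C@H]2[C@H]1[C@@H](OC(=O)/C(C)=C\C)C[C@@]1(C)O[C@@H]1[C@H]1O[C@H]1C(=C)C2=O
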